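**Retrosynthetic overview**

1. Labels: rings A (left phenoxy), B, C (central), D, E (right phenoxy). Ring C: C1 (dioxin carbon next to the C2–OH carbon), C4 (furan-oxygen carbon), C5 (biaryl carbon), C6 (second dioxin carbon). Ring B: B1 (bears O–A), B5 and B6 (dioxin oxygens, B6 next to B1). Ring D: D1 (furan oxygen), D2 (bears O–E), D6 (biaryl carbon).
2. Feature: C1 is an oxygen-bearing carbon para to the furan-oxygen carbon C4 and next to C6. Ring C can therefore be a C4 dienone whose C1 is the spiro ketal carbon of a para-quinone monoketal carrying both dioxin oxygens, and one 1,2-shift of oxygen from C1 to the CH carbon C6 gives the dioxin.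
3. Disconnections: 24 ⇐ nine-fold O-demethylation of 23 ⇐ furan C4–O–D1 by intramolecular SNAr of 22 ⇐ Suzuki C5–D6 (14 + 21) ⇐ oxygen shift in spiroketal 13 ⇐ PhI(OAc)2 oxidation of bisphenol 12 ⇐ twofold Baeyer–Villiger of 10 ⇐ SNAr of salicylaldehyde 7 on fluoroaldehyde 9.
4. Fragments: 7 from 1 + 2 (Ullmann ether, Baeyer–Villiger, ortho-formylation); 9 by bromination of 8; 21 from 15 (Baeyer–Villiger, Ullmann ether with 18, ortho-lithiation/borylation).
5. Ring order: the five benzene rings are bought; spiro-dioxole (step 7), dioxin by ring expansion (step 8), furan (step 13).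

Key step: step 8

Remark: the target has no stereocentre and is achiral, so no enantiomer has to be chosen; the spiro carbon of 13 is the only stereogenic element on the route, is formed as a racemate and disappears in step 8.
Remark: aldehyde 15 is assumed to be purchasable; otherwise Vilsmeier formylation of 1-fluoro-3,5-dimethoxybenzene would supply it.

**Route**

Step 1
Reactants: 1 5-bromo-2,4-dimethoxybenzaldehyde; 2 3,5-dimethoxyphenol
Product: 3 5-(3,5-dimethoxyphenoxy)-2,4-dimethoxybenzaldehyde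
Conditions: CuI (10 mol%), N,N-dimethylglycine·HCl (30 mol%), Cs2CO3, dioxane, 100 °C
Reagents that add atoms: none
Why: Ullmann-type C–O coupling of an unhindered phenol with an aryl bromide that has only one ortho substituent, the non-enolisable aldehyde being inert to carbonate.

Step 2
Reactants: 3 5-(3,5-dimethoxyphenoxy)-2,4-dimethoxybenzaldehyde
Product: 5 5-(3,5-dimethoxyphenoxy)-2,4-dimethoxyphenol, via aryl formate 4 (not isolated)
Conditions: mCPBA, CH2Cl2, 0 °C → rt; then K2CO3, MeOH, rt
Reagents that add atoms: mCPBA, OOC(=O)c1cccc(Cl)c1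
Why: Baeyer–Villiger (Dakin-type) oxidation in which the ortho and para methoxy groups make aryl migration faster than hydride migration, followed by mild methanolysis of the formate.

Step 3
Reactants: 5 5-(3,5-dimethoxyphenoxy)-2,4-dimethoxyphenol
Product: 7 2-(3,5-dimethoxyphenoxy)-6-hydroxy-3,5-dimethoxybenzaldehyde, via salicyl alcohol 6 (not isolated)
Conditions: MgCl2, Et3N, (CH2O)n, MeCN, reflux
Reagents that add atoms: paraformaldehyde (formaldehyde), C=O
Why: Magnesium-mediated ortho-formylation (Casnati–Skattebøl), in which the magnesium phenoxide delivers formaldehyde only to the single free ortho carbon (between OH and the aryloxy group) and a second formaldehyde oxidises the hydroxymethyl intermediate.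

Step 4
Reactants: 8 4-fluoro-3-methoxybenzaldehyde
Product: 9 2-bromo-4-fluoro-5-methoxybenzaldehyde
Conditions: Br2, AcOH, rt → 40 °C
Reagents that add atoms: bromine, BrBr
Why: Electrophilic aromatic bromination directed para to the methoxy group (ortho to CHO), as with 3-methoxybenzaldehyde, on a ring deactivated enough to stop at monobromination.

Step 5
Reactants: 7 2-(3,5-dimethoxyphenoxy)-6-hydroxy-3,5-dimethoxybenzaldehyde; 9 2-bromo-4-fluoro-5-methoxybenzaldehyde
Product: 10 2-bromo-4-[3-(3,5-dimethoxyphenoxy)-2-formyl-4,6-dimethoxyphenoxy]-5-methoxybenzaldehyde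
Conditions: K2CO3, DMF, 100 °C
Reagents that add atoms: none
Why: SNAr in which the phenoxide of 7 displaces the fluoride para to the formyl group, fluoride being far more reactive than the ortho bromide in addition–elimination.

Step 6
Reactants: 10 2-bromo-4-[3-(3,5-dimethoxyphenoxy)-2-formyl-4,6-dimethoxyphenoxy]-5-methoxybenzaldehyde
Product: 12 2-(5-bromo-4-hydroxy-2-methoxyphenoxy)-6-(3,5-dimethoxyphenoxy)-3,5-dimethoxyphenol, via bis-formate 11 (not isolated)
Conditions: mCPBA (3 equiv), CH2Cl2, 0 °C → rt; then K2CO3, MeOH (degassed), 0 °C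
Reagents that add atoms: mCPBA, OOC(=O)c1cccc(Cl)c1
Why: Twofold Baeyer–Villiger oxidation in which each formyl group has an aryloxy donor ortho or para to it, so both aryl groups migrate and one methanolysis frees both phenols.

Step 7
Reactants: 12 2-(5-bromo-4-hydroxy-2-methoxyphenoxy)-6-(3,5-dimethoxyphenoxy)-3,5-dimethoxyphenol
Product: 13 (±)-5'-bromo-4-(3,5-dimethoxyphenoxy)-2',5,7-trimethoxyspiro[1,3-benzodioxole-2,1'-cyclohexa-2',5'-dien]-4'-one
Conditions: PhI(OAc)2 (1.05 equiv), MeCN (0.02 M), 0 °C; aq NaHCO3 work-up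
Reagents that add atoms: none
Why: Hypervalent-iodine oxidative dearomatisation of a para-aryloxyphenol, in which the unhindered, more acidic ring-C phenol should exchange onto iodine in preference to the ring-B phenol (flanked by two aryloxy groups, its methoxy groups only meta) and the ring-B hydroxyl then traps C1 in a 5-exo closure to the racemic spiroketal.

Step 8
Reactants: 13 (±)-5'-bromo-4-(3,5-dimethoxyphenoxy)-2',5,7-trimethoxyspiro[1,3-benzodioxole-2,1'-cyclohexa-2',5'-dien]-4'-one
Product: 14 4-bromo-9-(3,5-dimethoxyphenoxy)-1,6,8-trimethoxydibenzo[b,e][1,4]dioxin-3-ol (ring C: OH on C4, Br on C5, OMe on C2; B6–O–C1 and B5–O–C6)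
Conditions: TfOH (2 equiv), dry CH2Cl2, −20 °C → rt; quench into cold aq NaHCO3
Reagents that add atoms: none
Why: Proposed new method: protonation of the vinylogous-ester carbonyl oxygen on C4 gives a hydroxypentadienyl cation with positive charge on C2 and C6, the ketal oxygen attached to B5 bridges from C1 to the CH carbon C6 through a three-membered oxonium-like transition state while the oxygen on B6 stabilises the developing cation at C1, and loss of the C6 proton aromatises ring C irreversibly. The closest known reactions are the dienone–phenol rearrangement and the acid-induced 1,2-acyloxy shift of para-quinol acetates; a 1,2-shift of an aryloxy group of a quinone monoketal is not established chemistry. The six-membered dioxin ring is closed by expansion of the five-membered dioxole, formally a 6-exo attack of oxygen on C6 of the C6=C5 bond that runs through 3-exo bridging, and no stereocentre is formed because the spiro centre disappears. Two selectivities are needed: migration to C6 and not to C2, secured because a shift to the methoxy-bearing C2 gives a cation that cannot lose a proton and can only revert; and migration of the B5 oxygen and not the B6 oxygen, for which the substrate offers only an electronic bias (the B5 oxygen is ortho and para to the two ring-B methoxy groups, the B6 oxygen is meta to both and flanked by the aryloxy group) that must be confirmed on 14 by HMBC/NOE or X-ray analysis. Full O-protonation also suppresses ionisation of the ketal, whose ring-opened cation is electrophilic only at C1, C3 and C5 and so cannot lead to the dioxin, and water is excluded to avoid hydrolysis to the quinone.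

Step 9
Reactants: 15 2-fluoro-4,6-dimethoxybenzaldehyde
Product: 17 2-fluoro-4,6-dimethoxyphenol, via aryl formate 16 (not isolated)
Conditions: mCPBA, CH2Cl2, 0 °C → rt; then K2CO3, MeOH, rt
Reagents that add atoms: mCPBA, OOC(=O)c1cccc(Cl)c1
Why: Baeyer–Villiger oxidation in which the methoxy groups ortho and para to the formyl group ensure aryl migration and the aryl fluoride is inert.

Step 10
Reactants: 17 2-fluoro-4,6-dimethoxyphenol; 18 1-bromo-3,5-dimethoxybenzene
Product: 19 2-(3,5-dimethoxyphenoxy)-1-fluoro-3,5-dimethoxybenzene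
Conditions: CuI (10 mol%), picolinic acid (20 mol%), K3PO4, DMSO, 90 °C
Reagents that add atoms: none
Why: Ullmann-type C–O coupling under Cu/picolinic acid conditions suited to ortho,ortho'-disubstituted phenols, with an unhindered meta-substituted aryl bromide and a C–F bond that copper does not touch.

Step 11
Reactants: 19 2-(3,5-dimethoxyphenoxy)-1-fluoro-3,5-dimethoxybenzene
Product: 21 2-[3-(3,5-dimethoxyphenoxy)-2-fluoro-4,6-dimethoxyphenyl]-4,4,5,5-tetramethyl-1,3,2-dioxaborolane, via aryllithium 20 (not isolated)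
Conditions: n-BuLi, THF, −78 °C; then i-PrOBpin, −78 °C → rt
Reagents that add atoms: 2-isopropoxy-4,4,5,5-tetramethyl-1,3,2-dioxaborolane, CC(C)OB1OC(C)(C)C(C)(C)O1
Why: Directed ortho-metalation at the C–H flanked by fluorine and methoxy (D6), the most acidic site, at −78 °C where positions between two ether groups are lithiated only slowly and the ortho-fluoroaryllithium does not lose LiF before the borate traps it.

Step 12
Reactants: 14 4-bromo-9-(3,5-dimethoxyphenoxy)-1,6,8-trimethoxydibenzo[b,e][1,4]dioxin-3-ol; 21 2-[3-(3,5-dimethoxyphenoxy)-2-fluoro-4,6-dimethoxyphenyl]-4,4,5,5-tetramethyl-1,3,2-dioxaborolane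
Product: 22 4-[3-(3,5-dimethoxyphenoxy)-2-fluoro-4,6-dimethoxyphenyl]-9-(3,5-dimethoxyphenoxy)-1,6,8-trimethoxydibenzo[b,e][1,4]dioxin-3-ol
Conditions: SPhos Pd G3 (5 mol%), K3PO4, THF–H2O, 50 °C, 21 in excess
Reagents that add atoms: none
Why: Suzuki–Miyaura coupling with a dialkylbiarylphosphine precatalyst suited to hindered partners and to 2,6-disubstituted boronates prone to protodeboronation, the free phenol being tolerated as its phenoxide and the biaryl axis being of no consequence because it becomes planar in step 13.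

Step 13
Reactants: 22 4-[3-(3,5-dimethoxyphenoxy)-2-fluoro-4,6-dimethoxyphenyl]-9-(3,5-dimethoxyphenoxy)-1,6,8-trimethoxydibenzo[b,e][1,4]dioxin-3-ol
Product: 23 phlorofucofuroeckol A nona-O-methyl ether (the target skeleton with all nine hydroxyls as methyl ethers)
Conditions: Cs2CO3, DMSO, 120 °C
Reagents that add atoms: none
Why: Intramolecular SNAr in which the C4 phenoxide attacks the adjacent fluorine-bearing carbon D1 to close the five-membered furan ring, the fluoroarene being activated only inductively by its meta methoxy groups so that heat in a dipolar aprotic solvent is needed.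

Step 14
Reactants: 23 phlorofucofuroeckol A nona-O-methyl ether
Product: 24 phlorofucofuroeckol A
Conditions: BBr3 (excess), CH2Cl2, −78 °C → rt; MeOH then H2O; Sephadex LH-20 under argon
Reagents that add atoms: none
Why: Lewis-acid ether cleavage in which bromide attacks the methyl groups of the boron-complexed aryl methyl ethers, whereas the diaryl ether, dioxin and furan C–O bonds have no sp3 carbon and should stay intact.

**Compound list**

1 | 5-bromo-2,4-dimethoxybenzaldehyde | O=Cc1cc(Br)c(OC)cc1OC | starting material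
2 | 3,5-dimethoxyphenol | COc1cc(O)cc(OC)c1 | starting material
3 | 5-(3,5-dimethoxyphenoxy)-2,4-dimethoxybenzaldehyde | COc1cc(OC)cc(Oc2cc(C=O)c(OC)cc2OC)c1 | intermediate
4 | 5-(3,5-dimethoxyphenoxy)-2,4-dimethoxyphenyl formate (not isolated) | COc1cc(OC)cc(Oc2cc(OC=O)c(OC)cc2OC)c1 | intermediate
5 | 5-(3,5-dimethoxyphenoxy)-2,4-dimethoxyphenol | COc1cc(OC)cc(Oc2cc(O)c(OC)cc2OC)c1 | intermediate
6 | 3-(3,5-dimethoxyphenoxy)-2-(hydroxymethyl)-4,6-dimethoxyphenol (not isolated) | COc1cc(OC)cc(Oc2c(CO)c(O)c(OC)cc2OC)c1 | intermediate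
7 | 2-(3,5-dimethoxyphenoxy)-6-hydroxy-3,5-dimethoxybenzaldehyde | COc1cc(OC)cc(Oc2c(C=O)c(O)c(OC)cc2OC)c1 | intermediate
8 | 4-fluoro-3-methoxybenzaldehyde | COc1cc(C=O)ccc1F | starting material
9 | 2-bromo-4-fluoro-5-methoxybenzaldehyde | COc1cc(C=O)c(Br)cc1F | intermediate
10 | 2-bromo-4-[3-(3,5-dimethoxyphenoxy)-2-formyl-4,6-dimethoxyphenoxy]-5-methoxybenzaldehyde | COc1cc(OC)cc(Oc2c(C=O)c(Oc3cc(Br)c(C=O)cc3OC)c(OC)cc2OC)c1 | intermediate
11 | bis-formate of 12 (not isolated) | COc1cc(OC)cc(Oc2c(OC=O)c(Oc3cc(Br)c(OC=O)cc3OC)c(OC)cc2OC)c1 | intermediate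
12 | 2-(5-bromo-4-hydroxy-2-methoxyphenoxy)-6-(3,5-dimethoxyphenoxy)-3,5-dimethoxyphenol | COc1cc(OC)cc(Oc2c(O)c(Oc3cc(Br)c(O)cc3OC)c(OC)cc2OC)c1 | intermediate
13 | (±)-5'-bromo-4-(3,5-dimethoxyphenoxy)-2',5,7-trimethoxyspiro[1,3-benzodioxole-2,1'-cyclohexa-2',5'-dien]-4'-one (racemic) | O=C1C=C(OC)C2(C=C1Br)Oc1c(O2)c(OC)cc(OC)c1Oc1cc(OC)cc(OC)c1 | intermediate
14 | 4-bromo-9-(3,5-dimethoxyphenoxy)-1,6,8-trimethoxydibenzo[b,e][1,4]dioxin-3-ol | COc1cc(OC)cc(Oc2c(OC)cc(OC)c3c2Oc2c(OC)cc(O)c(Br)c2O3)c1 | intermediate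
15 | 2-fluoro-4,6-dimethoxybenzaldehyde | COc1cc(OC)c(C=O)c(F)c1 | starting material
16 | 2-fluoro-4,6-dimethoxyphenyl formate (not isolated) | COc1cc(OC)c(OC=O)c(F)c1 | intermediate
17 | 2-fluoro-4,6-dimethoxyphenol | COc1cc(OC)c(O)c(F)c1 | intermediate
18 | 1-bromo-3,5-dimethoxybenzene | COc1cc(Br)cc(OC)c1 | starting material
19 | 2-(3,5-dimethoxyphenoxy)-1-fluoro-3,5-dimethoxybenzene | COc1cc(OC)cc(Oc2c(F)cc(OC)cc2OC)c1 | intermediate
20 | [3-(3,5-dimethoxyphenoxy)-2-fluoro-4,6-dimethoxyphenyl]lithium (not isolated) | [Li]c1c(F)c(Oc2cc(OC)cc(OC)c2)c(OC)cc1OC | intermediate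
21 | 2-[3-(3,5-dimethoxyphenoxy)-2-fluoro-4,6-dimethoxyphenyl]-4,4,5,5-tetramethyl-1,3,2-dioxaborolane | CC1(C)OB(OC1(C)C)c1c(F)c(Oc2cc(OC)cc(OC)c2)c(OC)cc1OC | intermediate
22 | 4-[3-(3,5-dimethoxyphenoxy)-2-fluoro-4,6-dimethoxyphenyl]-9-(3,5-dimethoxyphenoxy)-1,6,8-trimethoxydibenzo[b,e][1,4]dioxin-3-ol | COc1cc(OC)cc(Oc2c(OC)cc(OC)c3c2Oc2c(OC)cc(O)c(-c4c(F)c(Oc5cc(OC)cc(OC)c5)c(OC)cc4OC)c2O3)c1 | intermediate
23 | phlorofucofuroeckol A nona-O-methyl ether | COc1cc(OC)cc(Oc2c(OC)cc(OC)c3c2Oc2c(OC)cc4oc5c(Oc6cc(OC)cc(OC)c6)c(OC)cc(OC)c5c4c2O3)c1 | intermediate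
24 | phlorofucofuroeckol A (achiral) | Oc1cc(O)cc(Oc2c(O)cc(O)c3c2Oc2c(O)cc4oc5c(Oc6cc(O)cc(O)c6)c(O)cc(O)c5c4c2O3)c1 | target

**Step count**

Total: 14 steps. Longest linear sequence: 10 steps (1, 2, 3, 5, 6, 7, 8, 12, 13, 14).

**Steps most likely to fail**

Step 8 (Proposed new method). The O-protonated dienone is a well-stabilised cation, so the oxygen shift may be too slow, and on warming ketal cleavage to the quinone and the catechol or intermolecular arylation may take over. The B6 oxygen may also migrate in place of the B5 oxygen and give the regioisomeric dioxin. The fallback is a known twofold SNAr annulation of a catechol with an ortho-difluoroarene; it sets out from 7 and comes back to the route at 14. Dakin oxidation of 7 (H2O2, NaOH, THF–H2O) would give 3-(3,5-dimethoxyphenoxy)-4,6-dimethoxybenzene-1,2-diol F1. Purchased 3,4-difluoro-5-methoxybenzaldehyde F2 would be brominated (Br2, AcOH) para to the methoxy group to 2-bromo-3,4-difluoro-5-methoxybenzaldehyde F3. F1 and F3 with K2CO3 in degassed DMF (60 °C, then 120 °C) should give 4-bromo-9-(3,5-dimethoxyphenoxy)-1,6,8-trimethoxydibenzo[b,e][1,4]dioxine-3-carbaldehyde F4. The more acidic hydroxyl of F1 (on B6, flanked by the aryloxy group) should displace the fluoride para to the formyl group first, and the B5 oxygen then closes the ring on the neighbouring fluoride; the orientation would be checked by HMBC and any regioisomer separated. Baeyer–Villiger oxidation of F4 (mCPBA, then K2CO3/MeOH) via the aryl formate F5 gives 14.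

Step 12. Protodeboronation of the 2-fluoro-6-methoxyaryl boronate 21 may outrun transmetalation with the electron-rich, doubly ortho-substituted bromophenol, and oxidative addition itself may be slow. The fallback moves the cross-coupling to the start, where the bromide is activated by an ortho formyl group and has one ortho substituent only; it sets out from 9 and 21 and comes back at 22. Suzuki coupling of 9 with 21 would give 2-[3-(3,5-dimethoxyphenoxy)-2-fluoro-4,6-dimethoxyphenyl]-4-fluoro-5-methoxybenzaldehyde F6. SNAr of 7 on F6 (K2CO3, DMF) at the fluoride para to the formyl group gives the dialdehyde diaryl ether F7 (the C5-aryl analogue of 10). Twofold Baeyer–Villiger oxidation via the bis-formate F8 gives the bisphenol F9 (the C5-aryl analogue of 12). PhI(OAc)2 then gives the spiroketal F10 (the C5-aryl analogue of 13), and the acid-induced oxygen shift of step 8 applied to F10 gives 22 directly.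

Step 13. Addition of the phenoxide to a fluoroarene that carries three ether groups may be too slow, and prolonged heating in base may degrade the electron-rich phenol. The fallback uses a fluorine-free D ring and an oxidative C–O closure; it sets out from 14 (with 5 as second component) and comes back at 23. Phenol 5 would be converted (Tf2O, pyridine, CH2Cl2) into 5-(3,5-dimethoxyphenoxy)-2,4-dimethoxyphenyl trifluoromethanesulfonate F11. Miyaura borylation (B2pin2, Pd(dppf)Cl2, KOAc, dioxane) gives 2-[5-(3,5-dimethoxyphenoxy)-2,4-dimethoxyphenyl]-4,4,5,5-tetramethyl-1,3,2-dioxaborolane F12. Suzuki coupling of F12 with 14 gives 4-[5-(3,5-dimethoxyphenoxy)-2,4-dimethoxyphenyl]-9-(3,5-dimethoxyphenoxy)-1,6,8-trimethoxydibenzo[b,e][1,4]dioxin-3-ol F13, a less hindered biaryl made from a stable boronate. Pd(II)-catalysed phenol-directed C–H activation/C–O cyclisation (Pd(OAc)2, 3-nitropyridine, tert-butyl peroxybenzoate, C6F6/DMI, 90 °C) at D1, the only free ortho C–H of ring D, then closes the furan to 23.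

**Further compounds**

F1 | step 8 | 3-(3,5-dimethoxyphenoxy)-4,6-dimethoxybenzene-1,2-diol | COc1cc(OC)cc(Oc2c(O)c(O)c(OC)cc2OC)c1
F2 | step 8 | 3,4-difluoro-5-methoxybenzaldehyde (purchased) | COc1cc(C=O)cc(F)c1F
F3 | step 8 | 2-bromo-3,4-difluoro-5-methoxybenzaldehyde | COc1cc(C=O)c(Br)c(F)c1F
F4 | step 8 | 4-bromo-9-(3,5-dimethoxyphenoxy)-1,6,8-trimethoxydibenzo[b,e][1,4]dioxine-3-carbaldehyde | COc1cc(OC)cc(Oc2c(OC)cc(OC)c3c2Oc2c(OC)cc(C=O)c(Br)c2O3)c1
F5 | step 8 | 4-bromo-9-(3,5-dimethoxyphenoxy)-1,6,8-trimethoxydibenzo[b,e][1,4]dioxin-3-yl formate | COc1cc(OC)cc(Oc2c(OC)cc(OC)c3c2Oc2c(OC)cc(OC=O)c(Br)c2O3)c1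
F6 | step 12 | 2-[3-(3,5-dimethoxyphenoxy)-2-fluoro-4,6-dimethoxyphenyl]-4-fluoro-5-methoxybenzaldehyde | COc1cc(C=O)c(cc1F)-c1c(F)c(Oc2cc(OC)cc(OC)c2)c(OC)cc1OC
F7 | step 12 | 4-[3-(3,5-dimethoxyphenoxy)-2-formyl-4,6-dimethoxyphenoxy]-2-[3-(3,5-dimethoxyphenoxy)-2-fluoro-4,6-dimethoxyphenyl]-5-methoxybenzaldehyde | COc1cc(OC)cc(Oc2c(C=O)c(Oc3cc(-c4c(F)c(Oc5cc(OC)cc(OC)c5)c(OC)cc4OC)c(C=O)cc3OC)c(OC)cc2OC)c1
F8 | step 12 | bis-formate of F9 | COc1cc(OC)cc(Oc2c(OC=O)c(Oc3cc(-c4c(F)c(Oc5cc(OC)cc(OC)c5)c(OC)cc4OC)c(OC=O)cc3OC)c(OC)cc2OC)c1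
F9 | step 12 | 2-{5-[3-(3,5-dimethoxyphenoxy)-2-fluoro-4,6-dimethoxyphenyl]-4-hydroxy-2-methoxyphenoxy}-6-(3,5-dimethoxyphenoxy)-3,5-dimethoxyphenol | COc1cc(OC)cc(Oc2c(O)c(Oc3cc(-c4c(F)c(Oc5cc(OC)cc(OC)c5)c(OC)cc4OC)c(O)cc3OC)c(OC)cc2OC)c1
F10 | step 12 | (±)-5'-[3-(3,5-dimethoxyphenoxy)-2-fluoro-4,6-dimethoxyphenyl]-4-(3,5-dimethoxyphenoxy)-2',5,7-trimethoxyspiro[1,3-benzodioxole-2,1'-cyclohexa-2',5'-dien]-4'-one | O=C1C=C(OC)C2(C=C1c1c(F)c(Oc3cc(OC)cc(OC)c3)c(OC)cc1OC)Oc1c(O2)c(OC)cc(OC)c1Oc1cc(OC)cc(OC)c1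
F11 | step 13 | 5-(3,5-dimethoxyphenoxy)-2,4-dimethoxyphenyl trifluoromethanesulfonate | COc1cc(OC)cc(Oc2cc(OS(=O)(=O)C(F)(F)F)c(OC)cc2OC)c1
F12 | step 13 | 2-[5-(3,5-dimethoxyphenoxy)-2,4-dimethoxyphenyl]-4,4,5,5-tetramethyl-1,3,2-dioxaborolane | COc1cc(OC)cc(Oc2cc(B3OC(C)(C)C(C)(C)O3)c(OC)cc2OC)c1
F13 | step 13 | 4-[5-(3,5-dimethoxyphenoxy)-2,4-dimethoxyphenyl]-9-(3,5-dimethoxyphenoxy)-1,6,8-trimethoxydibenzo[b,e][1,4]dioxin-3-ol | COc1cc(OC)cc(Oc2c(OC)cc(OC)c3c2Oc2c(OC)cc(O)c(-c4cc(Oc5cc(OC)cc(OC)c5)c(OC)cc4OC)c2O3)c1
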